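**Retrosynthetic overview**
1. The target 14 is the 1,3-bis(isobutyrate) of an achiral 2-arylglycerol. The two ester C–O bonds are cut last (14 ⇒ triol 12), and one CH2OH arm is traced back to a methyl ester (12 ⇒ dihydroxy ester 11).
2. The plan rests on the fully substituted benzylic carbinol carbon with its tertiary oxygen and one CH2–O arm. This O–C–CH2–O unit is read as O3–C4–C5–O1 of a 1,3-dioxolane whose C2 is a formaldehyde carbon (11 ⇒ methylene acetal 10).
3. Key disconnection: C4–O3, C4–C5 and C2–O1 of that dioxolane, so that the carbene carbon of aryl diazoacetate 6 is joined to two molecules of formaldehyde by carbonyl ylide formation and [3+2] cycloaddition. This is the only ring formed, and it is opened again in the next step.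
4. 6 ⇒ arylacetate 4 (diazo transfer) ⇒ arylmalonate 3 (dealkoxycarbonylation) ⇒ aryl bromide 1 + dimethyl malonate 2 (palladium-catalysed arylation).

Key step: step 4

Assumption: the target has no stereocentre, because its carbinol carbon carries two identical isobutyryloxymethyl arms, so racemic intermediates are sufficient and no step needs stereocontrol.

**Step 1**
Reactants: 1 1-bromo-2-methoxy-4-methylbenzene; 2 dimethyl malonate
Product: 3 dimethyl 2-(2-methoxy-4-methylphenyl)malonate
Conditions: Pd(dba)2 (2 mol %), P(t-Bu)3 (4 mol %), K3PO4 (3 equiv), 2 (1.2 equiv), toluene, 70 °C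
Reagents that add atoms: dimethyl malonate (compound 2), COC(=O)CC(=O)OC
Why: Palladium-catalysed malonate α-arylation (Buchwald–Hartwig-type enolate coupling), in which zerovalent palladium carrying the bulky, electron-rich P(t-Bu)3 inserts into the hindered C–Br bond and reductively eliminates the aryl–malonate bond, while the acidic product rests as its enolate and is not arylated twice.

**Step 2**
Reactants: 3 dimethyl 2-(2-methoxy-4-methylphenyl)malonate
Product: 4 methyl 2-(2-methoxy-4-methylphenyl)acetate
Conditions: LiCl (2 equiv), H2O (2 equiv), DMSO, 150 °C
Reagents that add atoms: none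
Why: Krapcho dealkoxycarbonylation, in which the chloride-assisted loss of one CO2Me group as CO2 and methanol in hot wet DMSO is easy because the developing carbanion is benzylic and ester-stabilised, and the aryl methyl ether and the remaining ester are inert to these neutral conditions.

**Step 3**
Reactants: 4 methyl 2-(2-methoxy-4-methylphenyl)acetate; 5 4-acetamidobenzenesulfonyl azide
Product: 6 methyl 2-diazo-2-(2-methoxy-4-methylphenyl)acetate
Conditions: 5 (1.3 equiv), DBU (1.5 equiv), MeCN, 0 °C to rt
Reagents that add atoms: 4-acetamidobenzenesulfonyl azide (compound 5), CC(=O)Nc1ccc(cc1)S(=O)(=O)N=[N+]=[N-]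
Why: Regitz diazo transfer, in which DBU deprotonates the benzylic ester α-carbon, the enolate attacks the terminal nitrogen of the sulfonyl azide and the adduct fragments to the diazo ester and the sulfonamide, a sequence that is routine for ortho-substituted arylacetates.

**Step 4**
Reactants: 6 methyl 2-diazo-2-(2-methoxy-4-methylphenyl)acetate; 7 formaldehyde (monomer, two molecules incorporated)
Product: 10 methyl 4-(2-methoxy-4-methylphenyl)-1,3-dioxolane-4-carboxylate (racemic), via rhodium carbenoid 8 (not isolated), via carbonyl ylide 9 (not isolated)
Conditions: Rh2(OAc)4 (2 mol %), CH2O gas (from paraformaldehyde cracked at 160 °C, N2 stream, large excess, fed throughout), 4 Å MS, CH2Cl2, 0 °C; 6 added over 4 h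
Reagents that add atoms: formaldehyde (compound 7, two molecules), C=O
Why: Proposed new method: Rh2(OAc)4, a divalent rhodium dimer, expels N2 from 6 to give the electrophilic donor/acceptor carbenoid 8, the oxygen of one formaldehyde attacks its carbene carbon to form carbonyl ylide 9 (C4–O3 bond), and this 1,3-dipole adds across the C=O of a second formaldehyde so that the aryl- and ester-stabilised carbanionic terminus bonds to the carbonyl carbon (C4–C5) and the CH2=O+ terminus bonds to the carbonyl oxygen (C2–O1). The closest known reaction type is the Rh2(OAc)4-catalysed three-component union of methyl aryldiazoacetates with two molecules of an aromatic aldehyde, which gives 4-aryl-1,3-dioxolane-4-carboxylates by the same ylide formation and [3+2] capture; the new element is monomeric formaldehyde in both carbonyl roles. The 1,3-dioxolane, the only ring formed, closes by an intermolecular suprafacial [3+2] (4π + 2π) dipolar cycloaddition of the ylide onto the aldehyde carbonyl. C4 is the only new stereocentre and, with an achiral catalyst and achiral partners, nothing controls it, so 10 should form as a racemate, which is harmless because C4 becomes non-stereogenic in the target. The step needs chemoselectivity for bimolecular ylide capture over closure of 9 to the glycidate, over 1,5-insertion of 8 into the ortho-OCH3 C–H bonds and over carbene dimerisation, and it needs the head-to-tail regiochemistry; the first is secured by slow addition of 6 into a continuously renewed large excess of the smallest aldehyde, the second by the low reactivity of primary methoxy C–H bonds toward donor/acceptor carbenoids at 0 °C, and the regiochemistry by the polarity match of the nucleophilic ylide carbon with the electrophilic carbonyl carbon.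

**Step 5**
Reactants: 10 methyl 4-(2-methoxy-4-methylphenyl)-1,3-dioxolane-4-carboxylate (racemic)
Product: 11 methyl 2,3-dihydroxy-2-(2-methoxy-4-methylphenyl)propanoate (racemic)
Conditions: HCl (3 M in MeOH), reflux, slow distillation of CH2(OMe)2
Reagents that add atoms: none
Why: Acid-catalysed transacetalisation (methanolysis of a cyclic formal), in which the methylene unit is passed to methanol as volatile dimethoxymethane whose removal drives the exchange, while the neighbouring ester carbonyl disfavours ionisation of the tertiary benzylic C–O bond despite the electron-rich ring and the methyl ester cannot be changed by methanol.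

**Step 6**
Reactants: 11 methyl 2,3-dihydroxy-2-(2-methoxy-4-methylphenyl)propanoate (racemic)
Product: 12 2-(2-methoxy-4-methylphenyl)propane-1,2,3-triol
Conditions: LiAlH4 (3 equiv), THF, 0 °C to rt; then H2O, aq. NaOH
Reagents that add atoms: none
Why: Hydride reduction of an ester by LiAlH4, in which the two hydroxyls are merely deprotonated to alkoxides and the ester is reduced to the primary alcohol, making the two CH2OH arms identical and so removing the stereocentre.

**Step 7**
Reactants: 12 2-(2-methoxy-4-methylphenyl)propane-1,2,3-triol; 13 isobutyryl chloride (2-methylpropanoyl chloride)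
Product: 14 2-hydroxy-2-(2-methoxy-4-methylphenyl)propane-1,3-diyl bis(2-methylpropanoate)
Conditions: 13 (2.2 equiv), pyridine (4 equiv), CH2Cl2, −10 °C to rt
Reagents that add atoms: isobutyryl chloride (compound 13, two molecules), CC(C)C(Cl)=O
Why: Base-mediated O-acylation with an acid chloride (nucleophilic acyl substitution), in which the two primary hydroxyls react readily whereas the tertiary benzylic hydroxyl, crowded by the ortho-methoxy ring and two substituted methylene groups, should not be acylated by a branched acid chloride in the absence of an acyl-transfer catalyst.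

**Compound list**
1 | 1-bromo-2-methoxy-4-methylbenzene | Cc1ccc(Br)c(OC)c1 | starting material
2 | dimethyl malonate | COC(=O)CC(=O)OC | starting material
3 | dimethyl 2-(2-methoxy-4-methylphenyl)malonate | COC(=O)C(C(=O)OC)c1ccc(C)cc1OC | intermediate
4 | methyl 2-(2-methoxy-4-methylphenyl)acetate | COC(=O)Cc1ccc(C)cc1OC | intermediate
5 | 4-acetamidobenzenesulfonyl azide | CC(=O)Nc1ccc(cc1)S(=O)(=O)N=[N+]=[N-] | starting material
6 | methyl 2-diazo-2-(2-methoxy-4-methylphenyl)acetate | COC(=O)C(=[N+]=[N-])c1ccc(C)cc1OC | intermediate
7 | formaldehyde (monomeric gas, generated by cracking commercial paraformaldehyde) | C=O | starting material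
8 | rhodium carbenoid: the carbene of 6 bound to one rhodium of Rh2(OAc)4 (acetate bridges written as ions) | COC(=O)C(c1ccc(C)cc1OC)=[Rh+2][Rh+2].CC(=O)[O-].CC(=O)[O-].CC(=O)[O-].CC(=O)[O-] | intermediate
9 | carbonyl ylide: the carbene carbon of 6 bonded to the oxygen of formaldehyde, carbanion at the aryl/ester carbon, O+=CH2 terminus | COC(=O)[C-](c1ccc(C)cc1OC)[O+]=C | intermediate
10 | methyl 4-(2-methoxy-4-methylphenyl)-1,3-dioxolane-4-carboxylate (racemic) | COC(=O)C1(c2ccc(C)cc2OC)COCO1 | intermediate
11 | methyl 2,3-dihydroxy-2-(2-methoxy-4-methylphenyl)propanoate (racemic) | COC(=O)C(O)(CO)c1ccc(C)cc1OC | intermediate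
12 | 2-(2-methoxy-4-methylphenyl)propane-1,2,3-triol | OCC(O)(CO)c1ccc(C)cc1OC | intermediate
13 | isobutyryl chloride (2-methylpropanoyl chloride) | CC(C)C(Cl)=O | starting material
14 | 2-hydroxy-2-(2-methoxy-4-methylphenyl)propane-1,3-diyl bis(2-methylpropanoate) | COc1cc(C)ccc1C(O)(COC(=O)C(C)C)COC(=O)C(C)C | target

**Total step count:** 7
**Longest linear sequence:** 7 steps (1 to 14; the cracking of paraformaldehyde is a reagent preparation within step 4)

**Steps most likely to fail**

Step 4 (proposed new method). The ylide may collapse to the glycidate, or the carbenoid may insert into the ortho-methoxy C–H bonds or dimerise, faster than a second formaldehyde is captured. Polymerisation of formaldehyde would lower its effective concentration and make this worse. The fallback uses known chemistry, sets out from 4 and comes back at 11. Arylacetate 4 is heated with paraformaldehyde, K2CO3 and n-Bu4NI in toluene at 80 °C. Aldol addition should give methyl 3-hydroxy-2-(2-methoxy-4-methylphenyl)propanoate F1, which loses water in the same flask to methyl 2-(2-methoxy-4-methylphenyl)prop-2-enoate F2. Upjohn dihydroxylation of the 1,1-disubstituted alkene (K2OsO4·2H2O cat., NMO, acetone/H2O, rt) should then deliver racemic 11. The route continues with steps 6 and 7.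

Step 5. The transacetalisation of a formal that is deactivated by the adjacent ester may be slow or incomplete, and long exposure to hot acid may erode material. The fallback replaces solvolysis by acylative ring opening, sets out from 10 and comes back at 14. LiAlH4 in THF should reduce 10 to [4-(2-methoxy-4-methylphenyl)-1,3-dioxolan-4-yl]methanol F3. Acylation with 13 and pyridine in CH2Cl2 should give [4-(2-methoxy-4-methylphenyl)-1,3-dioxolan-4-yl]methyl 2-methylpropanoate F4. Treatment of F4 with 13 and catalytic ZnCl2 in CH2Cl2 at 0 °C is the known cleavage of cyclic formals by acid chlorides. It should acylate the less hindered primary ring oxygen and leave the tertiary oxygen as its chloromethyl ether, 2-(chloromethoxy)-2-(2-methoxy-4-methylphenyl)propane-1,3-diyl bis(2-methylpropanoate) F5. Stirring F5 with aqueous NaHCO3 in THF should hydrolyse the α-chloro ether to the hemiformal 2-(hydroxymethoxy)-2-(2-methoxy-4-methylphenyl)propane-1,3-diyl bis(2-methylpropanoate) F6, which loses formaldehyde to give 14.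

Step 1. Reductive elimination at the ortho-substituted, electron-rich arylpalladium centre may be sluggish, so that hydrodebromination competes. The fallback avoids the cross-coupling, sets out from 1 and comes back at 6. Magnesium insertion in THF should give (2-methoxy-4-methylphenyl)magnesium bromide F7. Inverse addition of F7 to dimethyl oxalate (COC(=O)C(=O)OC) at −78 °C should give methyl 2-(2-methoxy-4-methylphenyl)-2-oxoacetate F8. Condensation with 4-methylbenzenesulfonohydrazide in MeOH at 60 °C should give methyl 2-(2-methoxy-4-methylphenyl)-2-[2-(4-methylbenzenesulfonyl)hydrazinylidene]acetate F9 as a mixture of C=N isomers. Bamford–Stevens elimination of sulfinate with DBU in CH2Cl2 at rt should then give 6.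

**Further compounds**
F1 | step 4 | methyl 3-hydroxy-2-(2-methoxy-4-methylphenyl)propanoate (racemic, not isolated) | COC(=O)C(CO)c1ccc(C)cc1OC
F2 | step 4 | methyl 2-(2-methoxy-4-methylphenyl)prop-2-enoate | COC(=O)C(=C)c1ccc(C)cc1OC
F3 | step 5 | [4-(2-methoxy-4-methylphenyl)-1,3-dioxolan-4-yl]methanol (racemic) | OCC1(c2ccc(C)cc2OC)COCO1
F4 | step 5 | [4-(2-methoxy-4-methylphenyl)-1,3-dioxolan-4-yl]methyl 2-methylpropanoate (racemic) | CC(C)C(=O)OCC1(c2ccc(C)cc2OC)COCO1
F5 | step 5 | 2-(chloromethoxy)-2-(2-methoxy-4-methylphenyl)propane-1,3-diyl bis(2-methylpropanoate) | CC(C)C(=O)OCC(OCCl)(COC(=O)C(C)C)c1ccc(C)cc1OC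
F6 | step 5 | 2-(hydroxymethoxy)-2-(2-methoxy-4-methylphenyl)propane-1,3-diyl bis(2-methylpropanoate) (hemiformal, not isolated) | CC(C)C(=O)OCC(OCO)(COC(=O)C(C)C)c1ccc(C)cc1OC
F7 | step 1 | (2-methoxy-4-methylphenyl)magnesium bromide (not isolated) | Cc1ccc([Mg]Br)c(OC)c1
F8 | step 1 | methyl 2-(2-methoxy-4-methylphenyl)-2-oxoacetate | COC(=O)C(=O)c1ccc(C)cc1OC
F9 | step 1 | methyl 2-(2-methoxy-4-methylphenyl)-2-[2-(4-methylbenzenesulfonyl)hydrazinylidene]acetate (C=N isomer mixture) | COC(=O)C(=NNS(=O)(=O)c1ccc(C)cc1)c1ccc(C)cc1OC
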